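**Retrosynthetic overview**
1. Target 15 ⇐ triol 14 (primary OH → Cl last) ⇐ protected bromo-oxane 13.
2. Ring B (formed second): C7–O and C6–Br by 6-endo bromoetherification of tertiary alcohol 12 onto the (E)-C6=C7 alkene. The C3 carbinol comes from chelation-controlled MeMgBr addition to α-alkoxy ketone 11.
3. Key C5–C6 bond: the ketone homoenolate released from cyclopropanol 10 (C5 made nucleophilic) is coupled under palladium catalysis to (E)-alkenyl iodide 8 (C6).
4. 8 comes from ring-A methyl ketone 3 via silyl ether, alkyne 6 and Zr-catalysed carboalumination/iodination. 10 comes from D-glycerate acetonide 9 (source of C2) by Kulinkovich cyclopropanation.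
5. Ring A (formed first): enantioselective bromonium-induced cyclisation of (E)-geranylacetone 1 terminated by the ketone oxygen (sets C10, C11, C14).

Assumption and numbering: (E)-geranylacetone (≥96 % E) and methyl (4R)-2,2-dimethyl-1,3-dioxolane-4-carboxylate are bought. Carbons run C1 (CH2Cl), C2 (CHOH), C3 and C7 (oxane carbons on O), C6 (oxane CHBr), C8–C9 (ethylene link), C10 (ring-A CH), C11 (C(OH)Me), C14 (ring-A CHBr), C15 (CMe2).

Step 1
Reactants: 1 (5E)-6,10-dimethylundeca-5,9-dien-2-one [(E)-geranylacetone]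
Product: 3 4-[(1R,3R,6R)-3-bromo-6-hydroxy-2,2,6-trimethylcyclohexyl]butan-2-one, via bicyclic bromo enol ether 2 (not isolated)
Conditions: DBDMH (1.0 equiv), O,O′-[3,3′-bis(2,4,6-triisopropylphenyl)-1,1′-binaphthalene-2,2′-diyl] N-triflylphosphoramidothioate (10 mol %; antipode chosen to give the 3R bromide), toluene/CH2Cl2, −78 °C; then 1 M HCl, THF, 0 °C → rt
Reagents that add atoms: 1,3-dibromo-5,5-dimethylhydantoin (CC1(C)N(Br)C(=O)N(Br)C1=O); water (O)
Why: Proposed new method: the chiral Lewis-basic P=S catalyst takes Br+ from DBDMH and delivers it to one face of the terminal, most electron-rich alkene; the β-bromo cation is captured through a chair transition state by the (E)-alkene (Br and side chain equatorial) and the tertiary cation is trapped anti by the ketone oxygen, so the one enantiodetermining bromination fixes C14 (R) and relays it to C10 (R) and C11 (R), proton loss gives 2 and aqueous acid opens it to 3; the closest known reaction types are the chiral thiophosphoramide-catalysed bromonium polyene cyclisation of homogeranylarenes with DBDMH and the racemic bromonium- or mercury-induced cyclisation of geranylacetone-type ketones to bicyclic enol ethers.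

Step 2
Reactants: 3 4-[(1R,3R,6R)-3-bromo-6-hydroxy-2,2,6-trimethylcyclohexyl]butan-2-one
Product: 4 4-{(1R,3R,6R)-3-bromo-2,2,6-trimethyl-6-[(triethylsilyl)oxy]cyclohexyl}butan-2-one
Conditions: TESOTf (1.3 equiv), 2,6-lutidine (2 equiv), CH2Cl2, −78 → 0 °C
Reagents that add atoms: triethylsilyl trifluoromethanesulfonate (CC[Si](CC)(CC)OS(=O)(=O)C(F)(F)F)
Why: Silylation of the tertiary alcohol with a silyl triflate and a hindered base masks O-11, which would otherwise capture the C6/C7 bromonium ion of step 8 in a 6-exo closure; no stereocentre is touched.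

Step 3
Reactants: 4 4-{(1R,3R,6R)-3-bromo-2,2,6-trimethyl-6-[(triethylsilyl)oxy]cyclohexyl}butan-2-one
Product: 6 {[(1R,2R,4R)-4-bromo-2-(but-3-yn-1-yl)-1,3,3-trimethylcyclohexyl]oxy}triethylsilane, via enol phosphate 5 (not isolated)
Conditions: LiN(iPr)2 (1.1 equiv), THF, −78 °C; ClP(O)(OEt)2 (1.2 equiv), −78 °C → rt; then LiN(iPr)2 (2.3 equiv), −78 °C → rt
Reagents that add atoms: none
Why: Negishi conversion of a methyl ketone into a terminal alkyne (kinetic enolisation at CH3, O-phosphorylation, base-induced elimination of diethyl phosphate); the equatorial, neopentyl-type bromide has no antiperiplanar hydrogen and survives the amide base.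

Step 4
Reactants: 6 {[(1R,2R,4R)-4-bromo-2-(but-3-yn-1-yl)-1,3,3-trimethylcyclohexyl]oxy}triethylsilane
Product: 8 {[(1R,2R,4R)-4-bromo-2-[(3E)-4-iodo-3-methylbut-3-en-1-yl]-1,3,3-trimethylcyclohexyl]oxy}triethylsilane, via alkenylalane 7 (not isolated)
Conditions: AlMe3 (2.5 equiv), Cp2ZrCl2 (25 mol %), CH2Cl2, 0 °C → rt; then I2 (1.5 equiv), THF, −30 → 0 °C
Reagents that add atoms: trimethylaluminium (C[Al](C)C); iodine (II)
Why: Negishi zirconium-catalysed syn-carboalumination puts methyl on the internal and aluminium on the terminal alkyne carbon, and iodinolysis with retention gives the (E)-alkenyl iodide, which fixes the C6=C7 geometry.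

Step 5
Reactants: 9 methyl (4R)-2,2-dimethyl-1,3-dioxolane-4-carboxylate
Product: 10 1-[(4R)-2,2-dimethyl-1,3-dioxolan-4-yl]cyclopropan-1-ol
Conditions: EtMgBr (2.5 equiv, slow addition), Ti(OiPr)4 (20 mol %), THF, 0 °C → rt
Reagents that add atoms: ethylmagnesium bromide (CC[Mg]Br)
Why: Kulinkovich cyclopropanation of the ester through a titanacyclopropane; the dioxolane stereocentre (future C2, from D-glyceric acid) is not involved and is retained.

Step 6
Reactants: 8 {[(1R,2R,4R)-4-bromo-2-[(3E)-4-iodo-3-methylbut-3-en-1-yl]-1,3,3-trimethylcyclohexyl]oxy}triethylsilane; 10 1-[(4R)-2,2-dimethyl-1,3-dioxolan-4-yl]cyclopropan-1-ol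
Product: 11 (4E)-7-{(1R,3R,6R)-3-bromo-2,2,6-trimethyl-6-[(triethylsilyl)oxy]cyclohexyl}-1-[(4R)-2,2-dimethyl-1,3-dioxolan-4-yl]-5-methylhept-4-en-1-one
Conditions: Pd(OAc)2 (5 mol %), XPhos (10 mol %), K3PO4 (2 equiv), toluene, 60 °C
Reagents that add atoms: none
Why: Proposed new method: oxidative addition of the alkenyl iodide to zerovalent palladium, exchange of iodide for the cyclopropoxide, strain-driven β-carbon elimination to a palladium homoenolate and reductive elimination (made faster than β-hydride elimination by the bulky biarylphosphine) join C5, the β-carbon of the C3 ketone, to the alkenyl carbon C6, two centres that are both normally electrophilic, with retention of the (E)-geometry and without touching the alkyl bromide or the dioxolane stereocentre; the closest known reaction types are the palladium-catalysed ring-opening arylation of cyclopropanols and the palladium-catalysed coupling of zinc homoenolates with alkenyl halides and triflates.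

Step 7
Reactants: 11 (4E)-7-{(1R,3R,6R)-3-bromo-2,2,6-trimethyl-6-[(triethylsilyl)oxy]cyclohexyl}-1-[(4R)-2,2-dimethyl-1,3-dioxolan-4-yl]-5-methylhept-4-en-1-one
Product: 12 (2S,5E)-8-{(1R,3R,6R)-3-bromo-2,2,6-trimethyl-6-[(triethylsilyl)oxy]cyclohexyl}-2-[(4R)-2,2-dimethyl-1,3-dioxolan-4-yl]-6-methyloct-5-en-2-ol
Conditions: MeMgBr (3 equiv), Et2O/CH2Cl2, −78 °C
Reagents that add atoms: methylmagnesium bromide (C[Mg]Br)
Why: Cram-chelate-controlled Grignard addition: magnesium bridges the carbonyl oxygen and the dioxolane oxygen on the α-carbon and methyl attacks the face bearing the α-hydrogen, which sets C3 as S (dr ≥ 10:1 expected).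

Step 8
Reactants: 12 (2S,5E)-8-{(1R,3R,6R)-3-bromo-2,2,6-trimethyl-6-[(triethylsilyl)oxy]cyclohexyl}-2-[(4R)-2,2-dimethyl-1,3-dioxolan-4-yl]-6-methyloct-5-en-2-ol
Product: 13 {[(1R,2R,4R)-4-bromo-2-{2-[(2S,3R,6S)-3-bromo-6-[(4R)-2,2-dimethyl-1,3-dioxolan-4-yl]-2,6-dimethyloxan-2-yl]ethyl}-1,3,3-trimethylcyclohexyl]oxy}triethylsilane
Conditions: TBCO (2,4,4,6-tetrabromocyclohexa-2,5-dien-1-one, 1.1 equiv), MeNO2, 0 °C → rt, dark
Reagents that add atoms: 2,4,4,6-tetrabromocyclohexa-2,5-dien-1-one (O=C1C(Br)=CC(Br)(Br)C=C1Br)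
Why: Bromoetherification (bromonium-induced 6-endo cyclisation): Markovnikov attack of the tertiary hydroxyl at C7 anti to bromine on the (E)-alkene fixes Br trans to the C8 chain, and the chair transition state that keeps the bulky dioxolanyl group equatorial (C3 methyl axial) selects the alkene face, giving the 2,6-cis-dimethyl oxane with C6 R and C7 S.

Step 9
Reactants: 13 {[(1R,2R,4R)-4-bromo-2-{2-[(2S,3R,6S)-3-bromo-6-[(4R)-2,2-dimethyl-1,3-dioxolan-4-yl]-2,6-dimethyloxan-2-yl]ethyl}-1,3,3-trimethylcyclohexyl]oxy}triethylsilane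
Product: 14 (1R,2R,4R)-4-bromo-2-{2-[(2S,3R,6S)-3-bromo-6-[(1R)-1,2-dihydroxyethyl]-2,6-dimethyloxan-2-yl]ethyl}-1,3,3-trimethylcyclohexan-1-ol
Conditions: 2 M aq. HCl/THF (1:3), rt
Reagents that add atoms: none
Why: Acid-catalysed hydrolysis removes the acetonide and the tertiary triethylsilyl ether in one operation; all C–O bonds at stereocentres stay intact, and the β-bromo ether and tertiary alcohols tolerate dilute aqueous acid.

Step 10
Reactants: 14 (1R,2R,4R)-4-bromo-2-{2-[(2S,3R,6S)-3-bromo-6-[(1R)-1,2-dihydroxyethyl]-2,6-dimethyloxan-2-yl]ethyl}-1,3,3-trimethylcyclohexan-1-ol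
Product: 15 (1R,2R,4R)-4-bromo-2-{2-[(2S,3R,6S)-3-bromo-6-[(1S)-2-chloro-1-hydroxyethyl]-2,6-dimethyloxan-2-yl]ethyl}-1,3,3-trimethylcyclohexan-1-ol
Conditions: Ph3PCl2 (1.3 equiv), imidazole (2.5 equiv), CH2Cl2, 0 °C → rt
Reagents that add atoms: dichlorotriphenylphosphorane (ClP(Cl)(c1ccccc1)(c1ccccc1)c1ccccc1)
Why: Appel-type deoxychlorination: only the unhindered primary hydroxyl is activated (the secondary one is neopentyl-like, the tertiary one inert) and chloride displaces Ph3PO by SN2 at C1, so C2 keeps its geometry and its descriptor changes from R to S only because chlorine raises the priority of C1.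

**Compound list**
1 | (5E)-6,10-dimethylundeca-5,9-dien-2-one | CC(=O)CC/C=C(\C)CCC=C(C)C | starting material
2 | (4aR,6R,8aR)-6-bromo-2,5,5,8a-tetramethyl-4a,5,6,7,8,8a-hexahydro-4H-chromene | CC1(C)[C@H](Br)CC[C@@]2(C)OC(C)=CC[C@H]12 | intermediate
3 | 4-[(1R,3R,6R)-3-bromo-6-hydroxy-2,2,6-trimethylcyclohexyl]butan-2-one | CC1(C)[C@H](Br)CC[C@@](C)(O)[C@@H]1CCC(C)=O | intermediate
4 | 4-{(1R,3R,6R)-3-bromo-2,2,6-trimethyl-6-[(triethylsilyl)oxy]cyclohexyl}butan-2-one | CC1(C)[C@H](Br)CC[C@@](C)(O[Si](CC)(CC)CC)[C@@H]1CCC(C)=O | intermediate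
5 | 4-{(1R,3R,6R)-3-bromo-2,2,6-trimethyl-6-[(triethylsilyl)oxy]cyclohexyl}but-1-en-2-yl diethyl phosphate | CC1(C)[C@H](Br)CC[C@@](C)(O[Si](CC)(CC)CC)[C@@H]1CCC(=C)OP(=O)(OCC)OCC | intermediate
6 | {[(1R,2R,4R)-4-bromo-2-(but-3-yn-1-yl)-1,3,3-trimethylcyclohexyl]oxy}triethylsilane | CC1(C)[C@H](Br)CC[C@@](C)(O[Si](CC)(CC)CC)[C@@H]1CCC#C | intermediate
7 | [(1E)-4-{(1R,3R,6R)-3-bromo-2,2,6-trimethyl-6-[(triethylsilyl)oxy]cyclohexyl}-2-methylbut-1-en-1-yl]dimethylalane | CC1(C)[C@H](Br)CC[C@@](C)(O[Si](CC)(CC)CC)[C@@H]1CC/C(C)=C/[Al](C)C | intermediate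
8 | {[(1R,2R,4R)-4-bromo-2-[(3E)-4-iodo-3-methylbut-3-en-1-yl]-1,3,3-trimethylcyclohexyl]oxy}triethylsilane | CC1(C)[C@H](Br)CC[C@@](C)(O[Si](CC)(CC)CC)[C@@H]1CC/C(C)=C/I | intermediate
9 | methyl (4R)-2,2-dimethyl-1,3-dioxolane-4-carboxylate | COC(=O)[C@H]1COC(C)(C)O1 | starting material
10 | 1-[(4R)-2,2-dimethyl-1,3-dioxolan-4-yl]cyclopropan-1-ol | OC1(CC1)[C@H]2COC(C)(C)O2 | intermediate
11 | (4E)-7-{(1R,3R,6R)-3-bromo-2,2,6-trimethyl-6-[(triethylsilyl)oxy]cyclohexyl}-1-[(4R)-2,2-dimethyl-1,3-dioxolan-4-yl]-5-methylhept-4-en-1-one | CC1(C)[C@H](Br)CC[C@@](C)(O[Si](CC)(CC)CC)[C@@H]1CC/C(C)=C/CCC(=O)[C@H]1COC(C)(C)O1 | intermediate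
12 | (2S,5E)-8-{(1R,3R,6R)-3-bromo-2,2,6-trimethyl-6-[(triethylsilyl)oxy]cyclohexyl}-2-[(4R)-2,2-dimethyl-1,3-dioxolan-4-yl]-6-methyloct-5-en-2-ol | CC1(C)[C@H](Br)CC[C@@](C)(O[Si](CC)(CC)CC)[C@@H]1CC/C(C)=C/CC[C@](C)(O)[C@H]1COC(C)(C)O1 | intermediate
13 | {[(1R,2R,4R)-4-bromo-2-{2-[(2S,3R,6S)-3-bromo-6-[(4R)-2,2-dimethyl-1,3-dioxolan-4-yl]-2,6-dimethyloxan-2-yl]ethyl}-1,3,3-trimethylcyclohexyl]oxy}triethylsilane | CC1(C)[C@H](Br)CC[C@@](C)(O[Si](CC)(CC)CC)[C@@H]1CC[C@]1(C)O[C@](C)([C@H]2COC(C)(C)O2)CC[C@H]1Br | intermediate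
14 | (1R,2R,4R)-4-bromo-2-{2-[(2S,3R,6S)-3-bromo-6-[(1R)-1,2-dihydroxyethyl]-2,6-dimethyloxan-2-yl]ethyl}-1,3,3-trimethylcyclohexan-1-ol | CC1(C)[C@H](Br)CC[C@@](C)(O)[C@@H]1CC[C@]1(C)O[C@](C)([C@H](O)CO)CC[C@H]1Br | intermediate
15 | (1R,2R,4R)-4-bromo-2-{2-[(2S,3R,6S)-3-bromo-6-[(1S)-2-chloro-1-hydroxyethyl]-2,6-dimethyloxan-2-yl]ethyl}-1,3,3-trimethylcyclohexan-1-ol | CC1(C)[C@H](Br)CC[C@@](C)(O)[C@@H]1CC[C@]1(C)O[C@](C)([C@H](O)CCl)CC[C@H]1Br | target

**Step count**
Total: 10 steps. Longest linear sequence: 9 steps (steps 1–4 and 6–10, from 1 to 15).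

**Steps most likely to fail**

Step 1. Enantioselectivity with a ketone terminus is unproven, and enol ether 2 may itself consume Br+. The fallback sets out from 1 and returns at 3. Cyclise 1 without a chiral catalyst using Et2SBr·SbCl5Br in MeNO2 at −25 °C, where the oxocarbenium ion persists as its antimonate salt until the quench, to obtain the racemic bicyclic bromo enol ether F1. Hydrolyse with 1 M HCl to the racemic hydroxy ketone F2. Resolve F2 by preparative chiral SFC on an amylose carbamate phase and assign the (1R,3R,6R) enantiomer, which is 3, by anomalous-dispersion X-ray analysis.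

Step 6. β-Hydride elimination to the vinyl ketone, protonolysis to the ethyl ketone, or base-induced epimerisation at the dioxolane carbon next to the new ketone can intervene. The fallback sets out from 10 and returns at 11. Open 10 with NIS in CH2Cl2 at 0 °C to 1-[(4R)-2,2-dimethyl-1,3-dioxolan-4-yl]-3-iodopropan-1-one F3. Insert zinc (Zn dust, LiCl, THF, 25 °C) to obtain the stoichiometric zinc homoenolate {3-[(4R)-2,2-dimethyl-1,3-dioxolan-4-yl]-3-oxopropyl}zinc iodide F4. Couple F4 with 8 under base-free Negishi conditions (Pd2(dba)3, SPhos, THF, 25–40 °C) to reach 11.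

Step 8. Competing 5-exo closure to an oxolane with a tertiary bromide, attack on the wrong alkene face, or participation of the silyl ether can lower the yield. The fallback sets out from 12 and returns at 13. Cyclise with Hg(OCOCF3)2 in MeNO2 at −20 °C; this reversible anti oxymercuration should settle under thermodynamic control on the 6-endo organomercury trifluoroacetate F5. Then replace mercury by bromine with retention (Br2, pyridine, 0 °C, dark, O2 atmosphere to suppress radical chains) to give 13.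

Further compounds
F1 | step 1 | rac-(4aR,6R,8aR)-6-bromo-2,5,5,8a-tetramethyl-4a,5,6,7,8,8a-hexahydro-4H-chromene | CC1(C)[C@H](Br)CC[C@@]2(C)OC(C)=CC[C@H]12.CC1(C)[C@@H](Br)CC[C@]2(C)OC(C)=CC[C@@H]12
F2 | step 1 | rac-4-[(1R,3R,6R)-3-bromo-6-hydroxy-2,2,6-trimethylcyclohexyl]butan-2-one | CC1(C)[C@H](Br)CC[C@@](C)(O)[C@@H]1CCC(C)=O.CC1(C)[C@@H](Br)CC[C@](C)(O)[C@H]1CCC(C)=O
F3 | step 6 | 1-[(4R)-2,2-dimethyl-1,3-dioxolan-4-yl]-3-iodopropan-1-one | ICCC(=O)[C@H]1COC(C)(C)O1
F4 | step 6 | {3-[(4R)-2,2-dimethyl-1,3-dioxolan-4-yl]-3-oxopropyl}zinc iodide | I[Zn]CCC(=O)[C@H]1COC(C)(C)O1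
F5 | step 8 | {(2S,3R,6S)-2-(2-{(1R,3R,6R)-3-bromo-2,2,6-trimethyl-6-[(triethylsilyl)oxy]cyclohexyl}ethyl)-6-[(4R)-2,2-dimethyl-1,3-dioxolan-4-yl]-2,6-dimethyloxan-3-yl}mercury trifluoroacetate | CC1(C)[C@H](Br)CC[C@@](C)(O[Si](CC)(CC)CC)[C@@H]1CC[C@]1(C)O[C@](C)([C@H]2COC(C)(C)O2)CC[C@H]1[Hg]OC(=O)C(F)(F)F
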